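## Plan

- **Reading of the target:** the upper unit is a (2S,3R,4S)-flavan-3-ol (benzo ring A, pyran ring C, 4-hydroxyphenyl ring B). Its C-4 is bonded to C-6 of the lower unit, a (2R,3S,4R)-flavan-3,4-diol (benzo ring D, pyran ring F, 4-hydroxyphenyl ring E). Flavan locants are used for each unit.
- **Enabling feature:** in ring C, O-1 is a phenolic oxygen on C-8a, ortho to C-4a, and C-4 is a diarylmethine, so O-1=C-8a–C-4a=C-4 is a latent o-quinone methide. C-2 carries a para-oxygenated aryl group, so C-3=C-2 is a polarised styrene, and the 2,3-trans-3,4-trans pattern is what an E-alkene adding endo delivers.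
- **Cuts:** (a) ring C at C-4–C-3 and O-1–C-2 (hetero-[4+2]; the 3-OH is carried as a pinacolboryl group); (b) the C-4(upper)–C-6(lower) bond, to a 6-lithiated lower unit and a salicylaldehyde; (c) ring F at O-1–C-2, via the dihydroflavonol, to a chalcone epoxide.
- **Forward order:** chalcone, epoxide, ring F, reduction of the 4-ketone, 6-bromide, benzhydrol (interflavanyl bond), ring C last, C–B oxidation, deprotection.
- **Stereochemistry:** the lower unit comes from a Juliá–Colonna epoxidation (C-3), relayed to C-2 (inversion on ring closure) and C-4 (axial hydride). In the upper unit C-4 is set by a chiral Brønsted acid, C-3 and C-2 are relayed in the same cycloaddition, and C–B becomes C–O with retention.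

Key step: step 12

Remark: the catalyst of step 12 is (R)-3,3'-bis(2,4,6-triisopropylphenyl)-1,1'-binaphthyl-2,2'-diyl N-triflylphosphoramide; the R antipode is assumed to open the face of the o-quinone methide that leads to the upper C-4 configuration of 23. If the sense of induction is the opposite, the S antipode is used and nothing else changes.

Remark: CIP descriptors are quoted only where they were derived for that compound; the SMILES in the compound list define the stereochemistry of every compound.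

## Route

Step 1
Reactants: 1 1-(2,3,4-trihydroxyphenyl)ethan-1-one (gallacetophenone)
Product: 2 1-[3,4-bis(benzyloxy)-2-hydroxyphenyl]ethan-1-one
Conditions: BnBr (2.1 equiv), K2CO3, DMF, rt
Reagents that add atoms: benzyl bromide, BrCc1ccccc1
Why: Williamson etherification, in which the 2-OH is held in a hydrogen bond to the acetyl carbonyl and is the least nucleophilic, so two equivalents of benzyl bromide should alkylate the 4-OH and 3-OH and leave the chelated 2-OH free.

Step 2
Reactants: 2 1-[3,4-bis(benzyloxy)-2-hydroxyphenyl]ethan-1-one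
Product: 3 1-[3,4-bis(benzyloxy)-2-(methoxymethoxy)phenyl]ethan-1-one
Conditions: NaH, MOMCl, DMF, 0 °C → rt
Reagents that add atoms: chloromethyl methyl ether, COCCl
Why: NaH deprotonates the chelated phenol irreversibly and the phenoxide is alkylated by the reactive α-chloro ether (MOM ether formation), which blocks flavanone formation in steps 3 and 4.

Step 3
Reactants: 3 1-[3,4-bis(benzyloxy)-2-(methoxymethoxy)phenyl]ethan-1-one; 4 4-(benzyloxy)benzaldehyde
Product: 5 (2E)-1-[3,4-bis(benzyloxy)-2-(methoxymethoxy)phenyl]-3-[4-(benzyloxy)phenyl]prop-2-en-1-one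
Conditions: KOH, EtOH, rt
Reagents that add atoms: none
Why: Claisen–Schmidt condensation of the methyl ketone with the non-enolisable aldehyde gives the conjugated E-enone under thermodynamic control.

Step 4
Reactants: 5 (2E)-1-[3,4-bis(benzyloxy)-2-(methoxymethoxy)phenyl]-3-[4-(benzyloxy)phenyl]prop-2-en-1-one
Product: 6 [3,4-bis(benzyloxy)-2-(methoxymethoxy)phenyl]{(2R,3S)-3-[4-(benzyloxy)phenyl]oxiran-2-yl}methanone
Conditions: poly-L-leucine, urea–H2O2, DBU, THF, rt
Reagents that add atoms: urea–hydrogen peroxide, OO.NC(N)=O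
Why: Juliá–Colonna epoxidation, in which hydroperoxide adds to the enone held by the N-terminal NH groups of the helical poly-L-leucine, known to give the (αR,βS)-epoxide of chalcones with the trans geometry of the E-alkene; this step sets what becomes C-3 of the lower unit.

Step 5
Reactants: 6 [3,4-bis(benzyloxy)-2-(methoxymethoxy)phenyl]{(2R,3S)-3-[4-(benzyloxy)phenyl]oxiran-2-yl}methanone
Product: 8 (2R,3R)-7,8-bis(benzyloxy)-2-[4-(benzyloxy)phenyl]-3-hydroxy-2,3-dihydro-4H-chromen-4-one, via phenolic epoxide 7 (not isolated)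
Conditions: conc. HCl (cat.), MeOH/THF, 55 °C
Reagents that add atoms: none
Why: acid removes the MOM acetal and the freed phenol of 7 opens the epoxide at the benzylic carbon activated by the 4-benzyloxyphenyl group (6-endo opening, the known chalcone epoxide to dihydroflavonol cyclisation) with inversion, so αR,βS becomes 2R,3R with the diequatorial 2,3-trans arrangement, C-3 being untouched.

Step 6
Reactants: 8 (2R,3R)-7,8-bis(benzyloxy)-2-[4-(benzyloxy)phenyl]-3-hydroxy-2,3-dihydro-4H-chromen-4-one
Product: 9 (2R,3S,4R)-7,8-bis(benzyloxy)-2-[4-(benzyloxy)phenyl]-3,4-dihydro-2H-chromene-3,4-diol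
Conditions: NaBH4, MeOH/THF, 0 °C
Reagents that add atoms: none
Why: NaBH4 should add hydride to the C-4 carbonyl from the axial direction of the half-chair that holds the 2-aryl and 3-OH groups equatorial, the known course for 2,3-trans-dihydroflavonols, giving the equatorial 4-OH trans to the 3-OH.

Step 7
Reactants: 9 (2R,3S,4R)-7,8-bis(benzyloxy)-2-[4-(benzyloxy)phenyl]-3,4-dihydro-2H-chromene-3,4-diol
Product: 10 3,4-bis-O-(tert-butyldimethylsilyl) ether of 9 [(2R,3R,4R) by the sequence rule; spatial arrangement of 9 unchanged]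
Conditions: TBSOTf (2.5 equiv), 2,6-lutidine, CH2Cl2, 0 °C → rt
Reagents that add atoms: tert-butyldimethylsilyl triflate, CC(C)(C)[Si](C)(C)OS(=O)(=O)C(F)(F)F
Why: a silyl triflate with a hindered pyridine base silylates both secondary hydroxyls of the trans-diequatorial diol, giving base-stable and fluoride-labile protection for the organolithium step.

Step 8
Reactants: 10 3,4-bis-O-(tert-butyldimethylsilyl) ether of 9
Product: 11 6-bromo derivative of 10 [(2R,3R,4R)-7,8-bis(benzyloxy)-2-[4-(benzyloxy)phenyl]-6-bromo-3,4-bis(tert-butyldimethylsilyloxy)-3,4-dihydro-2H-chromene]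
Conditions: NBS (1.05 equiv), CH2Cl2, −20 → 0 °C, dark
Reagents that add atoms: N-bromosuccinimide, O=C1CCC(=O)N1Br
Why: electrophilic aromatic bromination should go to C-6 of ring D, which is ortho to the 7-benzyloxy group and para to the ring oxygen, whereas C-5 is activated only by the twisted 8-benzyloxy group and shielded by the 4-silyloxy group, and ring E has one activating oxygen only.

Step 9
Reactants: 12 2,3,4-trihydroxybenzaldehyde
Product: 13 3,4-bis(benzyloxy)-2-hydroxybenzaldehyde
Conditions: BnBr (2.05 equiv), K2CO3, DMF, rt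
Reagents that add atoms: benzyl bromide, BrCc1ccccc1
Why: Williamson etherification as in step 1, the 2-OH chelated to the formyl group being the least nucleophilic, so that the 4-OH and 3-OH are benzylated.

Step 10
Reactants: 11 6-bromo derivative of 10; 13 3,4-bis(benzyloxy)-2-hydroxybenzaldehyde
Product: 16 [3,4-bis(benzyloxy)-2-hydroxyphenyl](lower-unit-6-yl)methanol in which the lower unit is that of 10 (both carbinol epimers), via aryllithium 14 (not isolated), via sodium phenoxide 15 (not isolated)
Conditions: 11, t-BuLi (2.0 equiv), THF, −78 °C; then 15 [from 13 (1.3 equiv) and NaH, THF, 0 °C], −78 → −20 °C; H2O quench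
Reagents that add atoms: none
Why: bromine–lithium exchange gives aryllithium 14, which adds to the formyl group of the preformed sodium phenoxide 15 (1,2-addition of an organometallic to a salicylaldehyde, whose phenoxide tempers but does not block the aldehyde); the carbinol carbon forms as both epimers, which is of no consequence because it becomes trigonal in step 12.

Step 11
Reactants: 17 1-(benzyloxy)-4-ethynylbenzene
Product: 18 2-{(E)-2-[4-(benzyloxy)phenyl]ethenyl}-4,4,5,5-tetramethyl-1,3,2-dioxaborolane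
Conditions: pinacolborane (1.1 equiv), Cp2Zr(H)Cl (5 mol%), Et3N (10 mol%), neat, 60 °C
Reagents that add atoms: pinacolborane, CC1(C)OBOC1(C)C
Why: Cp2Zr(H)Cl-catalysed hydroboration of the terminal alkyne is a syn addition that places boron on the terminal carbon and should give the E-alkenylboronate only.

Step 12
Reactants: 16 [3,4-bis(benzyloxy)-2-hydroxyphenyl](lower-unit-6-yl)methanol; 18 2-{(E)-2-[4-(benzyloxy)phenyl]ethenyl}-4,4,5,5-tetramethyl-1,3,2-dioxaborolane
Product: 20 hexa-O-benzyl-bis-O-TBS dimer carrying the pinacolboryl group at C-3 of the upper unit (2,3-trans-3,4-trans ring C; centres arranged as in 23 with boron in place of the 3-oxygen), via o-quinone methide 19 (not isolated)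
Conditions: (R)-N-triflylphosphoramide of the remark (10 mol%), 18 (2.5 equiv), 5 Å molecular sieves, CH2Cl2, −40 → 0 °C
Reagents that add atoms: none
Why: Proposed new method: the acid dehydrates 16 to the E-configured o-quinone methide 19 (O-1=C-8a–C-4a=C-4, hydrogen-bonded to the chiral phosphoramide anion), and the alkenylboronate 18 adds across it in an asynchronous inverse-electron-demand hetero-[4+2] cycloaddition in which the boron-bearing carbon (C-3) bonds to C-4 ahead of O-1 to C-2; the closest known reaction type is the chiral Brønsted acid catalysed [4+2] cycloaddition of o-quinone methides from o-hydroxybenzhydrols with styrenes, and alkenylboronates are established 2π partners in carbo-Diels–Alder reactions but not with o-quinone methides. Ring C is closed intermolecularly in the [4+2] mode, its C-4–C-3 and O-1–C-2 bonds arising in the same event. C-4 is set by the catalyst, whose binaphthyl pocket should leave one face of 19 open, and C-3 and C-2 follow from C-4 by suprafacial addition of the E-alkene (2,3-trans) with the aryl group endo (2,4-cis, hence 3,4-trans), the all-equatorial arrangement that is also the thermodynamic one. The regioselectivity needed (O-1 to the aryl-bearing carbon) is secured because the 4-benzyloxyphenyl group alone stabilises positive charge at C-2, helped by hyperconjugation of the C–B bond, while the boryl group, unlike an alkoxy group, cannot polarise the alkene the other way. The facial selectivity cannot come from the lower unit, whose stereocentres are remote from C-4, and so rests on the catalyst; the chemoselectivity needed is ring closure in preference to loss of boron from the zwitterion, which the intramolecular phenolic oxygen and the non-nucleophilic medium should favour.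

Step 13
Reactants: 20 3-boryl dimer
Product: 21 hexa-O-benzyl-bis-O-TBS dimer with free 3-OH in the upper unit (centres arranged as in 23)
Conditions: H2O2 (30% aq.), NaOH (2 M aq.), THF, 0 °C → rt
Reagents that add atoms: hydrogen peroxide, OO
Why: oxidation of the secondary alkylboronate by hydroperoxide proceeds by 1,2-migration of carbon from boron to oxygen with retention, so the equatorial boryl group becomes the 3-OH of the upper unit, and no free phenol is present that alkaline peroxide could oxidise.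

Step 14
Reactants: 21 hexa-O-benzyl-bis-O-TBS dimer
Product: 22 hexa-O-benzyl ether of 23 (both 4'-, 7- and 8-hydroxyls benzylated; three free aliphatic hydroxyls)
Conditions: Bu4NF, AcOH, THF, rt → 40 °C
Reagents that add atoms: none
Why: fluoride cleaves both silyl ethers through pentacoordinate silicon, and acetic acid buffers the alkoxides so that the benzyl ethers and all six stereocentres remain untouched.

Step 15
Reactants: 22 hexa-O-benzyl ether of 23
Product: 23 (2R,3S,4R)-6-[(2S,3R,4S)-3,7,8-trihydroxy-2-(4-hydroxyphenyl)-3,4-dihydro-2H-chromen-4-yl]-2-(4-hydroxyphenyl)-3,4-dihydro-2H-chromene-3,4,7,8-tetrol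
Conditions: H2 (1 atm), Pd(OH)2/C, THF/MeOH, rt, argon filtration
Reagents that add atoms: none
Why: hydrogenolysis of the six aryl benzyl ethers over Pd(OH)2/C in a neutral medium should be much faster than cleavage of the free benzylic C-4–OH bond of the lower unit, which needs acid to become a leaving group, so the hexaphenol is released without change at any stereocentre.

## Compound list

1 | 1-(2,3,4-trihydroxyphenyl)ethan-1-one | CC(=O)c1ccc(O)c(O)c1O | starting material
2 | 1-[3,4-bis(benzyloxy)-2-hydroxyphenyl]ethan-1-one | CC(=O)c1ccc(OCc2ccccc2)c(OCc2ccccc2)c1O | intermediate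
3 | 1-[3,4-bis(benzyloxy)-2-(methoxymethoxy)phenyl]ethan-1-one | CC(=O)c1ccc(OCc2ccccc2)c(OCc2ccccc2)c1OCOC | intermediate
4 | 4-(benzyloxy)benzaldehyde | O=Cc1ccc(OCc2ccccc2)cc1 | starting material
5 | (2E)-1-[3,4-bis(benzyloxy)-2-(methoxymethoxy)phenyl]-3-[4-(benzyloxy)phenyl]prop-2-en-1-one | O=C(/C=C/c1ccc(OCc2ccccc2)cc1)c1ccc(OCc2ccccc2)c(OCc2ccccc2)c1OCOC | intermediate
6 | [3,4-bis(benzyloxy)-2-(methoxymethoxy)phenyl]{(2R,3S)-3-[4-(benzyloxy)phenyl]oxiran-2-yl}methanone | O=C([C@@H]1O[C@H]1c1ccc(OCc2ccccc2)cc1)c1ccc(OCc2ccccc2)c(OCc2ccccc2)c1OCOC | intermediate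
7 | [3,4-bis(benzyloxy)-2-hydroxyphenyl]{(2R,3S)-3-[4-(benzyloxy)phenyl]oxiran-2-yl}methanone | O=C([C@@H]1O[C@H]1c1ccc(OCc2ccccc2)cc1)c1ccc(OCc2ccccc2)c(OCc2ccccc2)c1O | intermediate
8 | (2R,3R)-7,8-bis(benzyloxy)-2-[4-(benzyloxy)phenyl]-3-hydroxy-2,3-dihydro-4H-chromen-4-one | O=C1c2ccc(OCc3ccccc3)c(OCc3ccccc3)c2O[C@H](c2ccc(OCc3ccccc3)cc2)[C@H]1O | intermediate
9 | (2R,3S,4R)-7,8-bis(benzyloxy)-2-[4-(benzyloxy)phenyl]-3,4-dihydro-2H-chromene-3,4-diol | C(c1ccccc1)Oc1ccc([C@H]2Oc3c(ccc(OCc4ccccc4)c3OCc3ccccc3)[C@@H](O)[C@@H]2O)cc1 | intermediate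
10 | (2R,3R,4R)-7,8-bis(benzyloxy)-2-[4-(benzyloxy)phenyl]-3,4-bis(tert-butyldimethylsilyloxy)-3,4-dihydro-2H-chromene | C(c1ccccc1)Oc1ccc([C@H]2Oc3c(ccc(OCc4ccccc4)c3OCc3ccccc3)[C@@H](O[Si](C)(C)C(C)(C)C)[C@@H]2O[Si](C)(C)C(C)(C)C)cc1 | intermediate
11 | (2R,3R,4R)-7,8-bis(benzyloxy)-2-[4-(benzyloxy)phenyl]-6-bromo-3,4-bis(tert-butyldimethylsilyloxy)-3,4-dihydro-2H-chromene | C(c1ccccc1)Oc1ccc([C@H]2Oc3c(cc(Br)c(OCc4ccccc4)c3OCc3ccccc3)[C@@H](O[Si](C)(C)C(C)(C)C)[C@@H]2O[Si](C)(C)C(C)(C)C)cc1 | intermediate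
12 | 2,3,4-trihydroxybenzaldehyde | O=Cc1ccc(O)c(O)c1O | starting material
13 | 3,4-bis(benzyloxy)-2-hydroxybenzaldehyde | O=Cc1ccc(OCc2ccccc2)c(OCc2ccccc2)c1O | intermediate
14 | 6-lithio derivative of 10 (aryllithium) | C(c1ccccc1)Oc1ccc([C@H]2Oc3c(cc([Li])c(OCc4ccccc4)c3OCc3ccccc3)[C@@H](O[Si](C)(C)C(C)(C)C)[C@@H]2O[Si](C)(C)C(C)(C)C)cc1 | intermediate
15 | sodium 2,3-bis(benzyloxy)-6-formylphenoxide | [Na+].[O-]c1c(C=O)ccc(OCc2ccccc2)c1OCc1ccccc1 | intermediate
16 | [3,4-bis(benzyloxy)-2-hydroxyphenyl]{(2R,3R,4R)-7,8-bis(benzyloxy)-2-[4-(benzyloxy)phenyl]-3,4-bis(tert-butyldimethylsilyloxy)-3,4-dihydro-2H-chromen-6-yl}methanol, both carbinol epimers | C(c1ccccc1)Oc1ccc([C@H]2Oc3c(cc(C(O)c4ccc(OCc5ccccc5)c(OCc5ccccc5)c4O)c(OCc4ccccc4)c3OCc3ccccc3)[C@@H](O[Si](C)(C)C(C)(C)C)[C@@H]2O[Si](C)(C)C(C)(C)C)cc1 | intermediate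
17 | 1-(benzyloxy)-4-ethynylbenzene | C#Cc1ccc(OCc2ccccc2)cc1 | starting material
18 | 2-{(E)-2-[4-(benzyloxy)phenyl]ethenyl}-4,4,5,5-tetramethyl-1,3,2-dioxaborolane | CC1(C)OB(/C=C/c2ccc(OCc3ccccc3)cc2)OC1(C)C | intermediate
19 | (6E)-2,3-bis(benzyloxy)-6-[(lower-unit-6-yl)methylidene]cyclohexa-2,4-dien-1-one, lower unit as in 10 (o-quinone methide) | C(c1ccccc1)Oc1ccc([C@H]2Oc3c(cc(/C=C4\C=CC(OCc5ccccc5)=C(OCc5ccccc5)C4=O)c(OCc4ccccc4)c3OCc3ccccc3)[C@@H](O[Si](C)(C)C(C)(C)C)[C@@H]2O[Si](C)(C)C(C)(C)C)cc1 | intermediate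
20 | upper unit 7,8-bis(benzyloxy)-2-[4-(benzyloxy)phenyl]-3-(4,4,5,5-tetramethyl-1,3,2-dioxaborolan-2-yl)chroman-4-yl (2,3-trans-3,4-trans) on C-6 of the lower unit of 10; centres arranged as in 23 | C(c1ccccc1)Oc1ccc([C@H]2Oc3c(cc([C@H]4c5ccc(OCc6ccccc6)c(OCc6ccccc6)c5O[C@@H](c5ccc(OCc6ccccc6)cc5)[C@@H]4B4OC(C)(C)C(C)(C)O4)c(OCc4ccccc4)c3OCc3ccccc3)[C@@H](O[Si](C)(C)C(C)(C)C)[C@@H]2O[Si](C)(C)C(C)(C)C)cc1 | intermediate
21 | hexa-O-benzyl-3,4-bis-O-TBS(lower unit) derivative of 23 with free upper 3-OH | C(c1ccccc1)Oc1ccc([C@H]2Oc3c(cc([C@H]4c5ccc(OCc6ccccc6)c(OCc6ccccc6)c5O[C@@H](c5ccc(OCc6ccccc6)cc5)[C@@H]4O)c(OCc4ccccc4)c3OCc3ccccc3)[C@@H](O[Si](C)(C)C(C)(C)C)[C@@H]2O[Si](C)(C)C(C)(C)C)cc1 | intermediate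
22 | hexa-O-benzyl ether of 23 (all six phenols benzylated) | C(c1ccccc1)Oc1ccc([C@H]2Oc3c(cc([C@H]4c5ccc(OCc6ccccc6)c(OCc6ccccc6)c5O[C@@H](c5ccc(OCc6ccccc6)cc5)[C@@H]4O)c(OCc4ccccc4)c3OCc3ccccc3)[C@@H](O)[C@@H]2O)cc1 | intermediate
23 | (2R,3S,4R)-6-[(2S,3R,4S)-3,7,8-trihydroxy-2-(4-hydroxyphenyl)-3,4-dihydro-2H-chromen-4-yl]-2-(4-hydroxyphenyl)-3,4-dihydro-2H-chromene-3,4,7,8-tetrol | Oc1ccc([C@H]2Oc3c(cc([C@H]4c5ccc(O)c(O)c5O[C@@H](c5ccc(O)cc5)[C@@H]4O)c(O)c3O)[C@@H](O)[C@@H]2O)cc1 | target

## Step count and risks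

Total step count: 15. Longest linear sequence: 13 steps (steps 1–8, 10, 12–15).

**Step 12.** Three processes may defeat it: loss of boron from the zwitterion after C-4–C-3 bond formation (formal alkenyl transfer instead of ring closure), insufficient facial control by the catalyst, and acid-induced ionisation at the silyloxy-bearing C-4 of the lower unit. The fallback sets out from 16 and 18 and comes back at 21, using known reactions only. Oxidative cleavage of the pinacol ester of 18 (NaIO4, NH4OAc, acetone/H2O) should give (E)-{2-[4-(benzyloxy)phenyl]ethenyl}boronic acid F1. The known chiral-diol-catalysed conjugate alkenylation of o-quinone methides (3,3'-dibromo-BINOL, 16 and F1, toluene) should then give the 2-(1,3-diarylallyl)phenol F2, with C-4 set by the diol and the E-alkene retained. Shi epoxidation of the alkene (fructose-derived ketone of the hand that gives the required face, Oxone (2KHSO5·KHSO4·K2SO4), buffered) should give the trans-epoxide F3. The phenol then opens F3 at the benzylic carbon with inversion (6-endo, cat. camphorsulfonic acid) to 21, the 2,3-trans relation coming from the trans-epoxide and the 3,4-trans relation from the epoxide face.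

**Step 15.** The risk is over-reduction, that is hydrogenolysis of the benzylic C-4–O bond of the lower unit alongside the benzyl ethers, and air oxidation of the free pyrogallol rings during isolation. The fallback sets out from 22 and comes back at 23 by changing the oxidation level at C-4. MnO2 (CH2Cl2) should oxidise only the benzylic 4-OH to the dihydroflavonol-type ketone F4. Hydrogenolysis (H2, Pd(OH)2/C), which an aryl ketone tolerates, should give the hexaphenolic ketone F5. NaBH4 (EtOH, 0 °C) should then reduce F5 to 23 with the same axial hydride delivery as in step 6.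

**Step 10.** The risk is incomplete addition to the deactivated phenoxide aldehyde, with the aryllithium consumed instead by proton transfer or by attack on a neighbouring benzyl ether. The fallback sets out from 13 (and 11) and comes back at 16 with a protected electrophile. Allylation of 13 (allyl bromide, K2CO3, DMF, 60 °C) should give 2-(allyloxy)-3,4-bis(benzyloxy)benzaldehyde F6. Addition of 14 (from 11 as in step 10) to F6 should give the O-allyl benzhydrol F7. Deallylation with Pd(PPh3)4 (cat.) and morpholine in THF, a neutral method that does not ionise the benzhydrol, should return 16.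

Further compounds
F1 | step 12 | (E)-{2-[4-(benzyloxy)phenyl]ethenyl}boronic acid | OB(O)/C=C/c1ccc(OCc2ccccc2)cc1
F2 | step 12 | 2,3-bis(benzyloxy)-6-{(E)-3-[4-(benzyloxy)phenyl]-1-(lower-unit-6-yl)prop-2-en-1-yl}phenol, lower unit as in 10, allylic centre arranged as upper C-4 of 23 | C(c1ccccc1)Oc1ccc([C@H]2Oc3c(cc([C@H](/C=C/c4ccc(OCc5ccccc5)cc4)c4ccc(OCc5ccccc5)c(OCc5ccccc5)c4O)c(OCc4ccccc4)c3OCc3ccccc3)[C@@H](O[Si](C)(C)C(C)(C)C)[C@@H]2O[Si](C)(C)C(C)(C)C)cc1
F3 | step 12 | trans-epoxide of F2 (oxirane from the E-alkene, oxygen on the face that becomes the upper 3-OH of 23) | C(c1ccccc1)Oc1ccc([C@H]2Oc3c(cc([C@H]([C@H]4O[C@@H]4c4ccc(OCc5ccccc5)cc4)c4ccc(OCc5ccccc5)c(OCc5ccccc5)c4O)c(OCc4ccccc4)c3OCc3ccccc3)[C@@H](O[Si](C)(C)C(C)(C)C)[C@@H]2O[Si](C)(C)C(C)(C)C)cc1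
F4 | step 15 | hexa-O-benzyl dimer with the lower unit as 3-hydroxychroman-4-one (4-ketone of 22) | C(c1ccccc1)Oc1ccc([C@H]2Oc3c(cc([C@H]4c5ccc(OCc6ccccc6)c(OCc6ccccc6)c5O[C@@H](c5ccc(OCc6ccccc6)cc5)[C@@H]4O)c(OCc4ccccc4)c3OCc3ccccc3)C(=O)[C@@H]2O)cc1
F5 | step 15 | hexaphenolic dimer with the lower unit as 3-hydroxychroman-4-one (4-ketone of 23) | Oc1ccc([C@H]2Oc3c(cc([C@H]4c5ccc(O)c(O)c5O[C@@H](c5ccc(O)cc5)[C@@H]4O)c(O)c3O)C(=O)[C@@H]2O)cc1
F6 | step 10 | 2-(allyloxy)-3,4-bis(benzyloxy)benzaldehyde | O=Cc1ccc(OCc2ccccc2)c(OCc2ccccc2)c1OCC=C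
F7 | step 10 | O-allyl ether of 16 at the phenolic oxygen, both carbinol epimers | C(c1ccccc1)Oc1ccc([C@H]2Oc3c(cc(C(O)c4ccc(OCc5ccccc5)c(OCc5ccccc5)c4OCC=C)c(OCc4ccccc4)c3OCc3ccccc3)[C@@H](O[Si](C)(C)C(C)(C)C)[C@@H]2O[Si](C)(C)C(C)(C)C)cc1
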